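**Retrosynthetic overview** (eudesmane numbering; ring A = C1–C5/C10, ring B = C5–C10)
1. The strategy rests on the C8 carbonyl of ring B, which lies between C7 and the neopentyl CH2 C9 beside quaternary C10. Ring B is cut at C7–C8 and C8–C9: C8 comes from CO, the other five ring atoms (C7=C6 vinyl on C5, cyclopropane C5–C9–C10) from a ring A vinylcyclopropane ([5+1]).
2. After the ring closure: 4α-OH-directed hydrogenation (C5), isopropylidene at C7 from acetone dimethyl ketal, angelate at C3, and last a Schenck ene reaction of the 7(11)-en-8-one (C11–OOH, C6=C7).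
3. Before it: C3 by CBS reduction of 2-methylcyclohex-2-en-1-one, C4 by anti dihydroxylation, C10 methyl by enolate methylation, vinyl by Stille coupling, cyclopropane (C9; sets C10) by 4α-OH-directed Simmons–Smith reaction.
4. Ring order: ring A is bought; the cyclopropane is a temporary ring (step 9); ring B closes in step 10.

Key step: step 10

Remark: α/β refer to the usual eudesmane drawing (C10 methyl β) and are used for the ring A intermediates too; the dione starting point is replaced by 2-methylcyclohex-2-en-1-one so that the trans C3/C4 diol follows from two reactions of predictable sense.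

**Step 1**
Reactants: 1 2-methylcyclohex-2-en-1-one
Product: 2 (S)-2-methylcyclohex-2-en-1-ol
Conditions: (R)-2-methyl-CBS-oxazaborolidine (10 mol %), BH3·SMe2, THF, −20 °C; MeOH
Reagents that add atoms: none
Why: Corey–Bakshi–Shibata reduction; with the 2-methylalkenyl arm as the large group the (R)-catalyst should give the (S)-carbinol, the future C3 (3β-O).

**Step 2**
Reactants: 2 (S)-2-methylcyclohex-2-en-1-ol
Product: 3 tert-butyldimethyl{[(1S)-2-methylcyclohex-2-en-1-yl]oxy}silane
Conditions: TBSCl, imidazole, DMF, rt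
Reagents that add atoms: tert-butyldimethylsilyl chloride, CC(C)(C)[Si](C)(C)Cl
Why: Imidazole-assisted silylation of the secondary allylic alcohol; no stereocentre is touched and the bulky ether will shield the β-face in step 3.

**Step 3**
Reactants: 3 silyl ether
Product: 4 (1S,2S,3S)-3-(tert-butyldimethylsilyloxy)-2-methylcyclohexane-1,2-diol
Conditions: OsO4 (2 mol %), NMO, acetone/H2O, rt
Reagents that add atoms: osmium tetroxide (catalytic oxygen carrier), O=[Os](=O)(=O)=O; N-methylmorpholine N-oxide, C[N+]1([O-])CCOCC1; water, O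
Why: Catalytic syn dihydroxylation; OsO4 should add to C4=C5 on the face opposite the pseudo-axial allylic silyloxy group (the normal anti sense for cyclic allylic ethers), which sets the 4α tertiary hydroxyl trans to the C3 oxygen and gives a C5 hydroxyl as a handle.

**Step 4**
Reactants: 4 diol
Product: 5 (2R,3S)-3-(tert-butyldimethylsilyloxy)-2-hydroxy-2-methylcyclohexan-1-one
Conditions: SO3·pyridine, DMSO, Et3N, CH2Cl2, 0 °C to rt
Reagents that add atoms: none
Why: Parikh–Doering oxidation takes only the secondary C5 alcohol and does not cleave the glycol; C4 has no hydrogen, so neither epimerisation nor β-elimination of the C3 silyloxy group can occur.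

**Step 5**
Reactants: 5 α-hydroxy ketone
Product: 6 (2R,3S)-3-(tert-butyldimethylsilyloxy)-2-methyl-2-(trimethylsilyloxy)cyclohexan-1-one
Conditions: TMSOTf, 2,6-lutidine, CH2Cl2, −78 °C
Reagents that add atoms: trimethylsilyl trifluoromethanesulfonate, C[Si](C)(C)OS(=O)(=O)C(F)(F)F
Why: Silyl triflate silylation of the hindered tertiary alcohol; masking it prevents α-ketol rearrangement, O-alkylation and silyl migration from the C3 oxygen in the two strong-base steps that follow.

**Step 6**
Reactants: 6 ketone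
Product: 8 (2R,3S,6RS)-3-(tert-butyldimethylsilyloxy)-2,6-dimethyl-2-(trimethylsilyloxy)cyclohexan-1-one, via lithium enolate 7 (not isolated)
Conditions: LiN(iPr)2, THF, −78 °C; MeI, −78 to −20 °C
Reagents that add atoms: iodomethane, CI
Why: Enolate alkylation; C10 is the only enolisable position (C4 is quaternary), so one enolate forms and iodomethane brings in the future C10 methyl, the new centre being a mixture that is flattened in step 7.

**Step 7**
Reactants: 8 methyl ketone
Product: 10 (5S,6R)-5-(tert-butyldimethylsilyloxy)-2,6-dimethyl-6-(trimethylsilyloxy)cyclohex-1-en-1-yl trifluoromethanesulfonate, via potassium enolate 9 (not isolated)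
Conditions: KN(SiMe3)2, THF, −78 °C; PhNTf2, −78 to 0 °C
Reagents that add atoms: N-phenylbis(trifluoromethanesulfonimide), O=S(=O)(N(c1ccccc1)S(=O)(=O)C(F)(F)F)C(F)(F)F
Why: Enol triflate formation; the only α-hydrogen left is the tertiary C10–H, so the tetrasubstituted C5=C10 enolate forms and is triflated on oxygen.

**Step 8**
Reactants: 10 enol triflate; 11 tributyl(vinyl)stannane
Product: 13 (1S,6S)-6-(tert-butyldimethylsilyloxy)-1,3-dimethyl-2-vinylcyclohex-2-en-1-ol, via trimethylsilyl-protected diene 12 (not isolated)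
Conditions: Pd(PPh3)4 (5 mol %), LiCl, THF, 65 °C; then K2CO3, MeOH, 0 °C to rt
Reagents that add atoms: tributyl(vinyl)stannane 11, C=C[Sn](CCCC)(CCCC)CCCC
Why: Stille coupling (zerovalent palladium, chloride-assisted for a triflate) puts the vinyl group C6=C7 on C5, and basic methanolysis then removes only the tertiary trimethylsilyl ether, avoiding acid at the ionisable dienyl carbinol.

**Step 9**
Reactants: 13 dienol; 14 diiodomethane
Product: 16 (1R,2S,3S,6R)-3-(tert-butyldimethylsilyloxy)-2,6-dimethyl-1-vinylbicyclo[4.1.0]heptan-2-ol (3β-silyloxy, 4α-hydroxy, cyclopropane C5–C9–C10 on the α-face, C10 methyl β, vinyl on C5), via ethylzinc alkoxide 15 (not isolated)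
Conditions: Et2Zn, CH2I2, CH2Cl2, −10 to 0 °C; aq. NH4Cl
Reagents that add atoms: diiodomethane 14, ICI
Why: Hydroxyl-directed Simmons–Smith cyclopropanation; the zinc alkoxide of the 4α-hydroxyl should deliver CH2 (C9) to the α-face of the allylic, tetrasubstituted C5=C10 bond, setting C10 (methyl β) and C5 together, while the homoallylic monosubstituted vinyl group reacts more slowly.

**Step 10**
Reactants: 16 vinylcyclopropane; 17 carbon monoxide
Product: 18 3β-(tert-butyldimethylsilyloxy)-4α-hydroxy-11,12,13-trinoreudesm-5-en-8-one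
Conditions: [Rh(dppp)]SbF6 (10 mol %, from [Rh(CO)2Cl]2, dppp, AgSbF6), CO/N2 (1:4, 1 atm), ClCH2CH2Cl, 85 °C
Reagents that add atoms: carbon monoxide 17, [C-]#[O+]
Why: Monovalent rhodium binds the vinyl group and adds oxidatively into the adjacent C5–C9 bond to give a σ,π-allyl rhodacycle of trivalent rhodium (η3 over C5–C6–C7, σ-bond to C9); CO inserts into Rh–C9 and reductive elimination between the acyl carbon C8 and C7 releases the 5-en-8-one. The closest known reaction is the rhodium-catalysed [5+1] cycloaddition of vinylcyclopropanes with CO to β,γ-cyclohexenones. Ring B closes as a formal [5+1] ring expansion, C7–C6–C5–C10–C9 plus C8, with C7–C8 and C8–C9 as the new bonds. No stereocentre is formed; C10 and its bonds to C1, C9 and the methyl group are untouched, so the configuration from step 9 becomes the ring-fusion configuration. The step needs cleavage of C5–C9 and not C5–C10 or C9–C10: only the two bonds at C5 are activated by the vinyl group, and of these the one to CH2 puts rhodium on a primary carbon instead of quaternary C10; since C10 has no hydrogen, the Rh–CH2 species cannot undergo β-hydride elimination to a diene. Aprotic conditions and low CO pressure are chosen so that the 5-ene does not move into conjugation before step 11.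

**Step 11**
Reactants: 18 β,γ-enone
Product: 19 3β-(tert-butyldimethylsilyloxy)-4α-hydroxy-11,12,13-trinor-5α-eudesman-8-one
Conditions: [Ir(cod)(PCy3)(py)]PF6 (5 mol %), H2 (1 atm), CH2Cl2, 0 °C to rt
Reagents that add atoms: none
Why: Hydroxyl-directed hydrogenation; the cationic iridium catalyst binds the allylic 4α-hydroxyl and adds H2 to the α-face of C5=C6, also the face away from the C10 methyl, so C5 should get its α-hydrogen (trans fusion) without passing through an enol.

**Step 12**
Reactants: 19 hydroxy ketone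
Product: 21 3β-(tert-butyldimethylsilyloxy)-4α,8-bis(trimethylsilyloxy)-11,12,13-trinor-5α-eudesm-7-ene, via ketone trimethylsilyl ether 20 (not isolated)
Conditions: TMSOTf (2.4 equiv), Et3N, CH2Cl2, 0 °C
Reagents that add atoms: trimethylsilyl trifluoromethanesulfonate, C[Si](C)(C)OS(=O)(=O)C(F)(F)F
Why: Silylation of the 4-hydroxyl followed by soft enolisation of the C8 ketone toward C7, the direction preferred over neopentyl C9 in a trans-fused 10-methyl ring B, should give the Δ7 silyl enol ether.

**Step 13**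
Reactants: 21 silyl enol ether; 22 2,2-dimethoxypropane
Product: 24 3β-(tert-butyldimethylsilyloxy)-4α-(trimethylsilyloxy)-5α-eudesm-7(11)-en-8-one, via methoxy ketone 23 (not isolated)
Conditions: 2,2-dimethoxypropane, TMSOTf (10 mol %), CH2Cl2, −78 °C; then DBU, rt to 40 °C
Reagents that add atoms: 2,2-dimethoxypropane 22, COC(C)(C)OC
Why: Mukaiyama aldol-type addition of the enol ether to the oxocarbenium ion of the acetone ketal forms C7–C11, and E1cB loss of methanol gives the tetrasubstituted conjugated isopropylidene ketone; only the C11 oxygen is β to the carbonyl, so the C4 oxygen is not at risk.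

**Step 14**
Reactants: 24 bis-silyl ether
Product: 25 3β,4α-dihydroxy-5α-eudesm-7(11)-en-8-one
Conditions: HF·pyridine, THF, 0 °C to rt
Reagents that add atoms: none
Why: Fluoride cleavage of both silyl ethers under non-basic conditions, so the 7(11)-ene stays in place and C5 is not enolised.

**Step 15**
Reactants: 25 diol; 26 angelic acid
Product: 27 3β-angeloyloxy-4α-hydroxy-5α-eudesm-7(11)-en-8-one
Conditions: angelic acid, 2,4,6-trichlorobenzoyl chloride, Et3N, toluene, rt; then 25, toluene, 75 °C
Reagents that add atoms: angelic acid 26, C/C=C(/C)C(=O)O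
Why: Yamaguchi-type esterification through the mixed anhydride, heated without DMAP to avoid Z to E isomerisation; only the secondary equatorial 3β-hydroxyl should react, the hindered tertiary 4α-hydroxyl stays free.

**Step 16**
Reactants: 27 angelate
Product: 28 3β-angeloyloxy-4α-hydroxy-11-hydroperoxy-5α-eudesm-6-en-8-one (CNP0161122.1; 3S,4S,5R,10R)
Conditions: O2, methylene blue, visible light, CH2Cl2, −20 °C
Reagents that add atoms: dioxygen, O=O
Why: Schenck ene reaction; singlet oxygen should add to the tetrasubstituted 7(11)-alkene of the s-cis enone with the usual enone regiochemistry (oxygen at the β-carbon C11, hydrogen taken from C6, the alkyl group geminal to the carbonyl), giving the C11 hydroperoxide and the C6=C7 enone without a new stereocentre, while the electron-poor angelate reacts more slowly and is not isomerised by the low-energy sensitiser.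

**Compound list**
1 | 2-methylcyclohex-2-en-1-one | CC1=CCCCC1=O | starting material
2 | (S)-2-methylcyclohex-2-en-1-ol | O[C@H]1CCCC=C1C | intermediate
3 | tert-butyldimethyl{[(1S)-2-methylcyclohex-2-en-1-yl]oxy}silane | CC(C)(C)[Si](C)(C)O[C@H]1CCCC=C1C | intermediate
4 | (1S,2S,3S)-3-(tert-butyldimethylsilyloxy)-2-methylcyclohexane-1,2-diol | CC(C)(C)[Si](C)(C)O[C@H]1CCC[C@H](O)[C@]1(C)O | intermediate
5 | (2R,3S)-3-(tert-butyldimethylsilyloxy)-2-hydroxy-2-methylcyclohexan-1-one | CC(C)(C)[Si](C)(C)O[C@H]1CCCC(=O)[C@]1(C)O | intermediate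
6 | (2R,3S)-3-(tert-butyldimethylsilyloxy)-2-methyl-2-(trimethylsilyloxy)cyclohexan-1-one | CC(C)(C)[Si](C)(C)O[C@H]1CCCC(=O)[C@]1(C)O[Si](C)(C)C | intermediate
7 | lithium enolate of 6 (C5–O, C5=C10) | CC(C)(C)[Si](C)(C)O[C@H]1CCC=C([O-])[C@]1(C)O[Si](C)(C)C.[Li+] | intermediate
8 | (2R,3S,6RS)-3-(tert-butyldimethylsilyloxy)-2,6-dimethyl-2-(trimethylsilyloxy)cyclohexan-1-one | CC(C)(C)[Si](C)(C)O[C@H]1CCC(C)C(=O)[C@]1(C)O[Si](C)(C)C | intermediate
9 | potassium enolate of 8 (tetrasubstituted C5=C10) | CC(C)(C)[Si](C)(C)O[C@H]1CCC(C)=C([O-])[C@]1(C)O[Si](C)(C)C.[K+] | intermediate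
10 | (5S,6R)-5-(tert-butyldimethylsilyloxy)-2,6-dimethyl-6-(trimethylsilyloxy)cyclohex-1-en-1-yl trifluoromethanesulfonate | CC(C)(C)[Si](C)(C)O[C@H]1CCC(C)=C(OS(=O)(=O)C(F)(F)F)[C@]1(C)O[Si](C)(C)C | intermediate
11 | tributyl(vinyl)stannane | C=C[Sn](CCCC)(CCCC)CCCC | starting material
12 | tert-butyl{[(1S,2S)-2,4-dimethyl-2-(trimethylsilyloxy)-3-vinylcyclohex-3-en-1-yl]oxy}dimethylsilane | CC(C)(C)[Si](C)(C)O[C@H]1CCC(C)=C(C=C)[C@]1(C)O[Si](C)(C)C | intermediate
13 | (1S,6S)-6-(tert-butyldimethylsilyloxy)-1,3-dimethyl-2-vinylcyclohex-2-en-1-ol | CC(C)(C)[Si](C)(C)O[C@H]1CCC(C)=C(C=C)[C@]1(C)O | intermediate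
14 | diiodomethane | ICI | starting material
15 | ethylzinc alkoxide of 13 | CC(C)(C)[Si](C)(C)O[C@H]1CCC(C)=C(C=C)[C@]1(C)O[Zn]CC | intermediate
16 | (1R,2S,3S,6R)-3-(tert-butyldimethylsilyloxy)-2,6-dimethyl-1-vinylbicyclo[4.1.0]heptan-2-ol | CC(C)(C)[Si](C)(C)O[C@H]1CC[C@]2(C)C[C@]2(C=C)[C@]1(C)O | intermediate
17 | carbon monoxide | [C-]#[O+] | starting material
18 | 3β-(tert-butyldimethylsilyloxy)-4α-hydroxy-11,12,13-trinoreudesm-5-en-8-one | CC(C)(C)[Si](C)(C)O[C@H]1CC[C@]2(C)CC(=O)CC=C2[C@]1(C)O | intermediate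
19 | 3β-(tert-butyldimethylsilyloxy)-4α-hydroxy-11,12,13-trinor-5α-eudesman-8-one | CC(C)(C)[Si](C)(C)O[C@H]1CC[C@]2(C)CC(=O)CC[C@H]2[C@]1(C)O | intermediate
20 | 3β-(tert-butyldimethylsilyloxy)-4α-(trimethylsilyloxy)-11,12,13-trinor-5α-eudesman-8-one | CC(C)(C)[Si](C)(C)O[C@H]1CC[C@]2(C)CC(=O)CC[C@H]2[C@]1(C)O[Si](C)(C)C | intermediate
21 | 3β-(tert-butyldimethylsilyloxy)-4α,8-bis(trimethylsilyloxy)-11,12,13-trinor-5α-eudesm-7-ene | CC(C)(C)[Si](C)(C)O[C@H]1CC[C@]2(C)CC(O[Si](C)(C)C)=CC[C@H]2[C@]1(C)O[Si](C)(C)C | intermediate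
22 | 2,2-dimethoxypropane | COC(C)(C)OC | starting material
23 | 3β-(tert-butyldimethylsilyloxy)-11-methoxy-4α-(trimethylsilyloxy)-5α-eudesman-8-one (C7 epimers) | CC(C)(C)[Si](C)(C)O[C@H]1CC[C@]2(C)CC(=O)C(C(C)(C)OC)C[C@H]2[C@]1(C)O[Si](C)(C)C | intermediate
24 | 3β-(tert-butyldimethylsilyloxy)-4α-(trimethylsilyloxy)-5α-eudesm-7(11)-en-8-one | CC(C)(C)[Si](C)(C)O[C@H]1CC[C@]2(C)CC(=O)C(=C(C)C)C[C@H]2[C@]1(C)O[Si](C)(C)C | intermediate
25 | 3β,4α-dihydroxy-5α-eudesm-7(11)-en-8-one | O[C@H]1CC[C@]2(C)CC(=O)C(=C(C)C)C[C@H]2[C@]1(C)O | intermediate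
26 | angelic acid, (Z)-2-methylbut-2-enoic acid | C/C=C(/C)C(=O)O | starting material
27 | 3β-angeloyloxy-4α-hydroxy-5α-eudesm-7(11)-en-8-one | C/C=C(/C)C(=O)O[C@H]1CC[C@]2(C)CC(=O)C(=C(C)C)C[C@H]2[C@]1(C)O | intermediate
28 | 3β-angeloyloxy-4α-hydroxy-11-hydroperoxy-5α-eudesm-6-en-8-one (CNP0161122.1) | C/C=C(/C)C(=O)O[C@H]1CC[C@]2(C)CC(=O)C(C(C)(C)OO)=C[C@H]2[C@]1(C)O | target

**Total step count:** 16. **Longest linear sequence:** 16 steps (1 to 28).

**Steps most likely to fail**

1. Step 10. Oxidative addition may be too slow at a fully substituted cyclopropane flanked by two quaternary carbons. The cationic metal may instead ionise the tertiary cyclopropylcarbinol, or the new 5-ene may drift into conjugation and scramble C5. Fallback, from enol triflate 10: Stille coupling with tributyl(3-methylbuta-1,2-dien-1-yl)stannane F1 (made from 3-chloro-3-methylbut-1-yne and Bu3SnLi/CuBr) should give the vinylallene trimethylsilyl ether F2. K2CO3/MeOH frees the vinylallene alcohol F3, and the 4α-OH-directed Simmons–Smith reaction gives the allenylcyclopropane F4. Allenylcyclopropanes are the most reactive established substrates for carbonylative [5+1] ring expansion ([Rh(CO)2Cl]2, CO 1 atm, toluene, 60 °C). The product is the cross-conjugated 3β-silyloxy-4α-hydroxyeudesma-5,7(11)-dien-8-one F5, which already carries C11–C13. Directed hydrogenation of its 5-ene with [Ir(cod)(PCy3)(py)]PF6 gives 3β-silyloxy-4α-hydroxy-5α-eudesm-7(11)-en-8-one F6, and HF·pyridine returns to the route at diol 25; steps 11–13 are then not needed.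

2. Step 9. The carbenoid may also attack the vinyl group (over-cyclopropanation), or the zinc iodide formed may ionise the tertiary dienyl alcohol. Fallback, from enol triflate 10: Sonogashira coupling with ethynyltrimethylsilane (PdCl2(PPh3)2, CuI, Et3N) gives the silylated enyne F7. K2CO3/MeOH removes both trimethylsilyl groups to give the enynol F8, whose only alkene is the allylic C5=C10 bond, the alkyne being inert to zinc carbenoids. Directed Simmons–Smith reaction gives the ethynylcyclopropane F9, and semihydrogenation (H2, Pd/CaCO3 poisoned with Pb(OAc)2, quinoline) returns to the route at vinylcyclopropane 16.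

3. Step 16. The ene reaction of the electron-poor enone may be slow enough that the angelate is also oxidised or isomerised on long irradiation, and the product hydroperoxide may decay during that time. Fallback, from silyl ether 24, with the order of the last steps changed: photooxygenation of 24, which has no angelate, gives the hydroperoxide F10. 2-Methoxypropene/PPTS protects it as the 2-methoxyprop-2-yl peroxyketal F11, and buffered TBAF/AcOH gives the diol peroxyketal F12. Esterification as in step 15 gives the angelate peroxyketal F13, and AcOH/THF/H2O releases the hydroperoxide, returning to the route at target 28.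

**Further compounds**
F1 | step 10 | tributyl(3-methylbuta-1,2-dien-1-yl)stannane | CC(C)=C=C[Sn](CCCC)(CCCC)CCCC
F2 | step 10 | analogue of 12 with 3-methylbuta-1,2-dien-1-yl in place of vinyl (vinylallene trimethylsilyl ether) | CC(C)(C)[Si](C)(C)O[C@H]1CCC(C)=C(C=C=C(C)C)[C@]1(C)O[Si](C)(C)C
F3 | step 10 | analogue of 13 with 3-methylbuta-1,2-dien-1-yl in place of vinyl (vinylallene alcohol) | CC(C)(C)[Si](C)(C)O[C@H]1CCC(C)=C(C=C=C(C)C)[C@]1(C)O
F4 | step 10 | analogue of 16 with 3-methylbuta-1,2-dien-1-yl on C5 (allenylcyclopropane, CH2 on the α-face) | CC(C)(C)[Si](C)(C)O[C@H]1CC[C@]2(C)C[C@]2(C=C=C(C)C)[C@]1(C)O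
F5 | step 10 | 3β-(tert-butyldimethylsilyloxy)-4α-hydroxyeudesma-5,7(11)-dien-8-one | CC(C)(C)[Si](C)(C)O[C@H]1CC[C@]2(C)CC(=O)C(=C(C)C)C=C2[C@]1(C)O
F6 | step 10 | 3β-(tert-butyldimethylsilyloxy)-4α-hydroxy-5α-eudesm-7(11)-en-8-one | CC(C)(C)[Si](C)(C)O[C@H]1CC[C@]2(C)CC(=O)C(=C(C)C)C[C@H]2[C@]1(C)O
F7 | step 9 | analogue of 12 with (trimethylsilyl)ethynyl in place of vinyl | CC(C)(C)[Si](C)(C)O[C@H]1CCC(C)=C(C#C[Si](C)(C)C)[C@]1(C)O[Si](C)(C)C
F8 | step 9 | analogue of 13 with ethynyl in place of vinyl (enynol) | CC(C)(C)[Si](C)(C)O[C@H]1CCC(C)=C(C#C)[C@]1(C)O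
F9 | step 9 | analogue of 16 with ethynyl on C5 (ethynylcyclopropane, CH2 on the α-face) | CC(C)(C)[Si](C)(C)O[C@H]1CC[C@]2(C)C[C@]2(C#C)[C@]1(C)O
F10 | step 16 | 3β-(tert-butyldimethylsilyloxy)-11-hydroperoxy-4α-(trimethylsilyloxy)-5α-eudesm-6-en-8-one | CC(C)(C)[Si](C)(C)O[C@H]1CC[C@]2(C)CC(=O)C(C(C)(C)OO)=C[C@H]2[C@]1(C)O[Si](C)(C)C
F11 | step 16 | 2-methoxyprop-2-yl peroxyketal of F10 | CC(C)(C)[Si](C)(C)O[C@H]1CC[C@]2(C)CC(=O)C(C(C)(C)OOC(C)(C)OC)=C[C@H]2[C@]1(C)O[Si](C)(C)C
F12 | step 16 | 3β,4α-dihydroxy-11-(2-methoxyprop-2-ylperoxy)-5α-eudesm-6-en-8-one | O[C@H]1CC[C@]2(C)CC(=O)C(C(C)(C)OOC(C)(C)OC)=C[C@H]2[C@]1(C)O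
F13 | step 16 | 3β-angeloyloxy-4α-hydroxy-11-(2-methoxyprop-2-ylperoxy)-5α-eudesm-6-en-8-one | C/C=C(/C)C(=O)O[C@H]1CC[C@]2(C)CC(=O)C(C(C)(C)OOC(C)(C)OC)=C[C@H]2[C@]1(C)O
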